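Abbreviations: TBS = tert-butyldimethylsilyl, TES = triethylsilyl, TBSO/TESO = the corresponding silyloxy groups. Atom numbers C1–C10 are those of the target skeleton: ring A is C1–C2–C3–C4–C5, ring B is C5–C6–C7–C8–C9–C10–C1. The face of ring A that carries the C1 methyl group is called β, the other α.

## Analysis of the target

The target 25 is a daucane-type hydroazulene: a cyclopentanone (ring A) fused through C1–C5 to a cycloheptene (ring B). Ring A carries the angular methyl on quaternary C1, the ketone at C2 and the tertiary carbinol with the isopropyl group at C4. Ring B carries the 4-methoxybenzoate on C6 and the only olefin, C8=C9, with a methyl on C8. There are four stereocentres, C1 (R), C4 (R), C5 (S) and C6 (S). The rings are trans-fused, the C1 methyl and the C4 hydroxyl are β, and H5, the isopropyl group and the C6 ester oxygen are α, so the C4 and C6 oxygens are anti across C5. The C4 hydroxyl is β to the C2 ketone, and to any C6 ketone made on the way, so dehydration and retro-aldol cleavage threaten under acid or base; the aryl ester and the β,γ-placed olefin are further sensitive points. The hard parts are the quaternary C1 between a carbonyl and the ring fusion, the congested run C4–C5–C6, and a seven-membered ring with one olefin in a defined position. The strategy rests on two features. First, C8=C9 and the oxygen-bearing C5–C6 bond are separated only by C7, which is the 1,4-pattern of the cycloheptadiene formed from a cis-divinylcyclopropane when C6 is read as an enol ether. Second, C1 with its methyl, C2, C3, C4 with hydroxyl and isopropyl, C5 and C6 are the ten carbons of terpinen-4-ol 1, whose carbinol carbon is C4.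

## Retrosynthetic reasoning

**C2 ketone and ester.** The C2 ketone of 25 is traced back to the secondary alcohol 24 and its TBS ether 23, and the ester C–O bond is cut to the diol 21 and 4-methoxybenzoyl chloride 22. Keeping C2 at the alcohol level until the end means that only one carbonyl (C6) is present when hydride is used, and only one acylable hydroxyl (C6–OH, next to the tertiary C4–OH) is present when the ester is made.

**C6 and C5.** The C6–H bond of 21 is cut to the β-hydroxy ketone 20. The free C4 hydroxyl sits on the β face and can carry the hydride to that face of C6, which puts the new hydroxyl α, anti to C4–OH, as required. Ketone 20 comes from the silyl enol ether 18 by desilylation; C5 becomes a stereocentre in that ketonisation, through the transient C4-silylated ketone 19.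

**C8 methyl.** The methyl on C8 of 18 is traced to the ester of 15 through the allylic alcohol 16 and its sulfonate 17. The ester is the acceptor group that the carbenoid chemistry needs on C8, and its removal by reduction and hydride displacement leaves the olefin at C8=C9.

**Ring B (key disconnection).** In 15 the bonds C7–C8 and C1–C10 are cut, giving the 2-silyloxydiene 9 and the vinyldiazoacetate 13. Forward, the rhodium carbenoid cyclopropanates the enol ether C6=C7 (C7–C8), and the cis-divinylcyclopropane 14 rearranges (C1–C10), which closes ring B, creates the quaternary C1 and places the olefin at C8=C9 and C6 at the enol ether level. No other cut makes two ring-B bonds and the C1 centre at once while leaving exactly the right unsaturation. C2 is carried through this step as its β-TBS ether and not as the ketone, for three reasons: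
- a C2 ketone would give an ene-dione with two enolisable ketones, so the enol ether at C6=C7 could not be made selectively;
- a C2 ketone would be reduced together with the ester afterwards;
- C10 must arrive on the α face of C1, the face of the isopropyl group; with the C2 and C4 silyloxy groups both β, that face becomes the less hindered one.

**Diazo component.** 13 is made from methyl acetoacetate 10 by diazo transfer (11), ketone reduction (12) and dehydration.

**Diene.** The enol ether of 9 comes from the methyl ketone 8, which has only this one carbonyl. 8 comes from the enal 6 by methyl addition (carbinol 7) and oxidation.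

**Ring A.** The C1=C5 olefin of 6 is cut by a retro-aldol condensation to the keto aldehyde 5, and 5 is the ozonolysis product of the cyclohexene 4. The six-membered ring of the terpene is thus contracted so that its olefinic carbons become C1 and C6.

**C2 oxygen and chirality.** 4 is the bis-silyl ether (via 3) of the cis-diol 2, and 2 is the allylic hydroxylation product of (S)-terpinen-4-ol 1. The oxygen enters at the ring methylene next to the methyl-bearing olefin carbon, which becomes C2. The C4 centre is bought with the terpene and is never touched.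

## Alternatives that were turned down

**Alternative 1:** Ring A is kept and both C1–C10 and C5–C6 are cut. Forward, a vinyl cuprate adds to C5 of a 4-hydroxycyclopentenone and the enolate is trapped at C1 with a butynyl halide, giving (2R,3R,4R)-2-(but-2-yn-1-yl)-3-ethenyl-4-hydroxy-2-methyl-4-(propan-2-yl)cyclopentan-1-one A1.
- For: C1 and C5 are set in one flask, trans to each other, by the dependable anti-alkylation of a β-substituted enolate. On the C5 configuration this is stronger than the chosen route, which leaves C5 to a later ketonisation.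
- Against: the cuprate must add syn to the C4 oxygen and anti to the isopropyl group, a choice left to one quaternary centre. Alkylation of a hindered cyclopentanone enolate competes with proton transfer to C3 and loss of the C4 oxygen. Ring B is still open after the key step: C7–C8 must be closed in a seven-membered mode against the easier six-membered one, and C6 in A1 has no oxygen.
- Comparison: the chosen route gives the complete ring B with C8=C9 and the C6 oxygen in place from one step, with fewer operations after it.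

**Alternative 2:** C1–C5 and C1–C10 are cut, and ring B is taken from a cresol ether. Forward, a dirhodium carboxylate decomposes an α-methyl diazoketone, the carbenoid carbon adds across the ipso–ortho bond and the bicyclic valence isomer opens to (3R,8aR)-4-methoxy-6,8a-dimethyl-3-(propan-2-yl)-3-(TESO)-3,8a-dihydroazulen-1(2H)-one A2.
- For: both rings and the quaternary C1 with the C2 ketone arise in one step from cheap aromatic material, without a labile vinyldiazo ester. On step count to the bicyclic skeleton it is stronger than the chosen route.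
- Against: C4 would be a tertiary benzylic carbinol that has to be made enantioselectively. C1 is set only by relay from C4. The α-methyl carbenoid can lose itself by 1,2-hydride shift. A2 is a triene with olefins at C5=C6, C7=C8 and C9=C10, none of which is the C8=C9 olefin wanted, so a 1,4-reduction of the diene beside an enol ether and a ketone would be needed.
- Comparison: the chosen route offers C4 from the chiral pool and a rearrangement that leaves exactly one olefin, at C8=C9.

**Alternative 3:** C1–C10 is cut inside a seven-membered allylic lactone. Forward, a lithium amide and a silyl chloride give the silyl ketene acetal, which rearranges through a ring-enforced boat to (1R,6S,7S)-6-(TBSO)-7-ethenyl-1,4-dimethylcyclohept-3-ene-1-carboxylic acid A3.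
- For: chirality transfer in such a ring-constrained Claisen is reliable, and A3 already has C5 and C6 with the right oxygen and relative configuration. On C5 and C6 it is stronger than the chosen route.
- Against: the lactone needs three stereocentres before the key step. Ring A must then be closed from a neopentyl carboxyl (C2) and a vinyl group (C4, C3) that brings neither the isopropyl group nor the C4 oxygen, so the oxygenated quaternary C4 would have to be created late on a crowded ring with no outside control.
- Comparison: the chosen route fixes C4 first, from the terpene, and builds the easier centres around it, in a shorter sequence.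

Key step: step 11

Remark (assumption 1): (S)-(+)-terpinen-4-ol 1 is taken to be available in high enantiomeric purity.
Remark (assumption 2): the sense of induction of the dirhodium prolinate on the 1,1-disubstituted enol ether of 9 is taken to be the one established for terminal alkenes, by which Rh2(S-DOSP)4 gives 14; if it is reversed on this substrate, Rh2(R-DOSP)4 is used with no other change.

## Route

Step 1
Reactants: 1 (S)-terpinen-4-ol, (1S)-4-methyl-1-(propan-2-yl)cyclohex-3-en-1-ol
Product: 2 (1R,3R)-4-methyl-1-(propan-2-yl)cyclohex-4-ene-1,3-diol (the two hydroxyls cis)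
Conditions: SeO2 (0.5 equiv), t-BuOOH, CH2Cl2, 0 °C to rt
Reagents that add atoms: tert-butyl hydroperoxide, CC(C)(C)OO (oxygen atom, passed on by selenium dioxide, O=[Se]=O)
Why: Allylic hydroxylation by ene reaction and [2,3]-sigmatropic shift; by the Guillemonat rules the oxygen enters at the ring methylene on the more substituted olefin terminus (the future C2), and pseudoaxial delivery anti to the equatorial isopropyl group should place it cis to the C4 hydroxyl. The minor epimer and any enone are removed by chromatography.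

Step 2
Reactants: 2 (1R,3R)-4-methyl-1-(propan-2-yl)cyclohex-4-ene-1,3-diol
Product: 3 (1R,3R)-3-(TBSO)-4-methyl-1-(propan-2-yl)cyclohex-4-en-1-ol
Conditions: TBSCl, imidazole, DMF, 0 °C to rt
Reagents that add atoms: tert-butyldimethylsilyl chloride, CC(C)(C)[Si](C)(C)Cl
Why: Silylation with a silyl chloride and imidazole takes the secondary allylic hydroxyl and leaves the hindered tertiary one.

Step 3
Reactants: 3 (1R,3R)-3-(TBSO)-4-methyl-1-(propan-2-yl)cyclohex-4-en-1-ol
Product: 4 (4R,6R)-6-(TBSO)-1-methyl-4-(propan-2-yl)-4-(TESO)cyclohex-1-ene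
Conditions: TESOTf, 2,6-lutidine, CH2Cl2, −78 to 0 °C
Reagents that add atoms: triethylsilyl trifluoromethanesulfonate, CC[Si](CC)(CC)OS(=O)(=O)C(F)(F)F
Why: Silyl triflate silylation of the tertiary alcohol; the ether prevents hemiketal formation and β-elimination in the next step and O–H insertion in the key step.

Step 4
Reactants: 4 (4R,6R)-6-(TBSO)-1-methyl-4-(propan-2-yl)-4-(TESO)cyclohex-1-ene
Product: 6 (3R,5R)-3-(TBSO)-2-methyl-5-(propan-2-yl)-5-(TESO)cyclopent-1-ene-1-carbaldehyde, via keto aldehyde 5 (not isolated)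
Conditions: O3, CH2Cl2/MeOH, −78 °C; Me2S; then Bn2NH2+ CF3CO2− (0.3 equiv), toluene, 50 °C
Reagents that add atoms: ozone, [O-][O+]=O
Why: Ozonolysis opens the only olefin to 5; the secondary ammonium salt turns the aldehyde into its enamine, which attacks the methyl ketone in a five-membered intramolecular aldol condensation, the standard ring contraction of 1-methylcyclohexenes. The terpene olefin carbons become C1 and C6, and C2 and C4 are not touched.

Step 5
Reactants: 6 (3R,5R)-3-(TBSO)-2-methyl-5-(propan-2-yl)-5-(TESO)cyclopent-1-ene-1-carbaldehyde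
Product: 7 1-[(3R,5R)-3-(TBSO)-2-methyl-5-(propan-2-yl)-5-(TESO)cyclopent-1-en-1-yl]ethan-1-ol (both carbinol epimers)
Conditions: MeMgBr, THF, −78 to 0 °C
Reagents that add atoms: methylmagnesium bromide, C[Mg]Br
Why: Grignard 1,2-addition to a β,β-disubstituted enal; the new carbinol centre is oxidised in the next step, so its configuration does not matter.

Step 6
Reactants: 7 1-[(3R,5R)-3-(TBSO)-2-methyl-5-(propan-2-yl)-5-(TESO)cyclopent-1-en-1-yl]ethan-1-ol
Product: 8 1-[(3R,5R)-3-(TBSO)-2-methyl-5-(propan-2-yl)-5-(TESO)cyclopent-1-en-1-yl]ethan-1-one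
Conditions: Dess–Martin periodinane, NaHCO3, CH2Cl2, 0 °C to rt
Reagents that add atoms: none
Why: Dess–Martin oxidation of the allylic alcohol under buffered conditions, which the silyl ethers tolerate.

Step 7
Reactants: 8 1-[(3R,5R)-3-(TBSO)-2-methyl-5-(propan-2-yl)-5-(TESO)cyclopent-1-en-1-yl]ethan-1-one
Product: 9 (1R,4R)-1-(TBSO)-2-methyl-4-(propan-2-yl)-4-(TESO)-3-[1-(TESO)ethenyl]cyclopent-2-ene
Conditions: TESOTf, Et3N, CH2Cl2, −78 to 0 °C
Reagents that add atoms: triethylsilyl trifluoromethanesulfonate, CC[Si](CC)(CC)OS(=O)(=O)C(F)(F)F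
Why: Soft enolisation of the methyl ketone with a silyl triflate and a tertiary amine removes a proton from the acetyl methyl group and gives the cross-conjugated 2-silyloxydiene; 8 has no other carbonyl, so there is no regiochemical choice between ketones.

Step 8
Reactants: 10 methyl acetoacetate (methyl 3-oxobutanoate)
Product: 11 methyl 2-diazo-3-oxobutanoate
Conditions: 4-acetamidobenzenesulfonyl azide, Et3N, MeCN, 0 °C to rt
Reagents that add atoms: 4-acetamidobenzenesulfonyl azide, CC(=O)Nc1ccc(cc1)S(=O)(=O)N=[N+]=[N-]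
Why: Regitz diazo transfer to the active methylene of a β-keto ester.

Step 9
Reactants: 11 methyl 2-diazo-3-oxobutanoate
Product: 12 methyl 2-diazo-3-hydroxybutanoate (racemic)
Conditions: NaBH4, MeOH, 0 °C
Reagents that add atoms: none
Why: Borohydride reduces the ketone and leaves the diazo ester; the carbinol centre is lost in the next step.

Step 10
Reactants: 12 methyl 2-diazo-3-hydroxybutanoate
Product: 13 methyl 2-diazobut-3-enoate
Conditions: POCl3, Et3N, CH2Cl2, 0 °C; kept as a cold pentane solution and used at once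
Reagents that add atoms: none
Why: Dehydration of the β-hydroxy α-diazo ester through its dichlorophosphate gives the vinyldiazoacetate; it is used immediately because it cyclises to a pyrazole on standing.

Step 11
Reactants: 9 (1R,4R)-1-(TBSO)-2-methyl-4-(propan-2-yl)-4-(TESO)-3-[1-(TESO)ethenyl]cyclopent-2-ene; 13 methyl 2-diazobut-3-enoate
Product: 15 methyl (1R,3R,8aR)-1-(TBSO)-8a-methyl-3-(propan-2-yl)-3,4-bis(TESO)-1,2,3,5,8,8a-hexahydroazulene-6-carboxylate, via cis-divinylcyclopropane 14 (not isolated)
Conditions: Rh2(S-DOSP)4 (2 mol %), hexanes, −40 °C, slow addition of 13 (3 equiv); then toluene, 80 °C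
Reagents that add atoms: none
Why: This is the tandem cyclopropanation and divinylcyclopropane (Cope) rearrangement of a vinyldiazoacetate with a 2-silyloxydiene under a chiral dirhodium tetraprolinate, the established formal [4+3] route to cyclohepta-1,4-dienes. The donor–acceptor carbenoid from 13 is electrophilic and adds to the terminal, electron-rich enol ether C6=C7 (forming C7–C8), not to the tetrasubstituted C1=C5 olefin and, cyclopropanation being much the faster process, not into the hindered allylic C2–H bond. Cyclopropane 14, with the vinyl group cis to the cyclopentenyl group, then undergoes the [3,3] shift through the boat transition state, breaking C6–C8 and joining C10 to C1. Ring B is therefore closed by pericyclic ring expansion of the three-membered ring and not by a polar end-to-end cyclisation, which is why the seven-membered ring forms readily. The new stereocentre C1 is fixed by the configuration of 14, set by the catalyst, because in the boat arrangement C10 can only reach the face of C1=C5 on which the cyclopropane sits. The substrate reinforces this, since the β face of ring A carries the C2 and C4 silyloxy groups and leaves the α face, the one required, as the more open one. C6 emerges as a silyl enol ether and C8=C9 as the only other ring olefin. The Z-methyl group and full substitution at C1 slow the Cope step, hence the warming; a cyclopropane formed with the two alkenyl groups trans can still enter the rearrangement by one-centre epimerisation of the donor–acceptor ring at that temperature.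

Step 12
Reactants: 15 methyl (1R,3R,8aR)-1-(TBSO)-8a-methyl-3-(propan-2-yl)-3,4-bis(TESO)-1,2,3,5,8,8a-hexahydroazulene-6-carboxylate
Product: 16 [(1R,3R,8aR)-1-(TBSO)-8a-methyl-3-(propan-2-yl)-3,4-bis(TESO)-1,2,3,5,8,8a-hexahydroazulen-6-yl]methanol
Conditions: i-Bu2AlH (3 equiv), CH2Cl2, −78 °C; KNaC4H4O6 (aq)
Reagents that add atoms: none
Why: 1,2-Reduction of the enoate to the allylic alcohol with an aluminium hydride; the silyl ethers and the hindered enol ether are inert at this temperature, and no ketone is present to be reduced with it.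

Step 13
Reactants: 16 [(1R,3R,8aR)-1-(TBSO)-8a-methyl-3-(propan-2-yl)-3,4-bis(TESO)-1,2,3,5,8,8a-hexahydroazulen-6-yl]methanol
Product: 18 (1R,3R,8aR)-1-(TBSO)-6,8a-dimethyl-3-(propan-2-yl)-3,4-bis(TESO)-1,2,3,5,8,8a-hexahydroazulene, via allylic mesylate 17 (not isolated)
Conditions: MsCl, Et3N, THF, −40 °C; then LiEt3BH, −40 to 0 °C
Reagents that add atoms: none
Why: Sulfonylation of the primary allylic alcohol and direct SN2 displacement by the borohydride; attack at the unhindered primary carbon leaves the olefin at C8=C9 and gives the C8 methyl group.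

Step 14
Reactants: 18 (1R,3R,8aR)-1-(TBSO)-6,8a-dimethyl-3-(propan-2-yl)-3,4-bis(TESO)-1,2,3,5,8,8a-hexahydroazulene
Product: 20 (1R,3R,3aR,8aR)-1-(TBSO)-3-hydroxy-6,8a-dimethyl-3-(propan-2-yl)-2,3,3a,5,8,8a-hexahydroazulen-4(1H)-one, via C4-silylated ketone 19 (not isolated)
Conditions: HF·pyridine, pyridine, THF, 0 °C to rt
Reagents that add atoms: none
Why: Fluoride cleaves the enol ether first, and the enol should ketonise while C4 still carries its TES group, so the proton is expected on the α face of C5, away from the C1 methyl and the C2 and C4 silyloxy groups, giving the trans ring fusion. The tertiary TES ether is then removed more slowly, while the far less labile secondary TBS ether at C2 should stay. The buffered, non-basic medium avoids retro-aldol cleavage and dehydration of the β-hydroxy ketone.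

Step 15
Reactants: 20 (1R,3R,3aR,8aR)-1-(TBSO)-3-hydroxy-6,8a-dimethyl-3-(propan-2-yl)-2,3,3a,5,8,8a-hexahydroazulen-4(1H)-one
Product: 21 (1R,3R,3aS,4S,8aR)-1-(TBSO)-6,8a-dimethyl-3-(propan-2-yl)-1,2,3,3a,4,5,8,8a-octahydroazulene-3,4-diol
Conditions: Me4NBH(OAc)3, MeCN/AcOH, −30 to 0 °C
Reagents that add atoms: none
Why: Evans–Saksena hydroxyl-directed reduction: the C4 hydroxyl exchanges onto boron and delivers hydride intramolecularly to the β face of the C6 carbonyl, so the new hydroxyl is α, anti to the C4 hydroxyl. C2 is not a ketone at this stage, so no second carbonyl competes.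

Step 16
Reactants: 21 (1R,3R,3aS,4S,8aR)-1-(TBSO)-6,8a-dimethyl-3-(propan-2-yl)-1,2,3,3a,4,5,8,8a-octahydroazulene-3,4-diol; 22 4-methoxybenzoyl chloride
Product: 23 (1R,3R,3aS,4S,8aR)-1-(TBSO)-3-hydroxy-6,8a-dimethyl-3-(propan-2-yl)-1,2,3,3a,4,5,8,8a-octahydroazulen-4-yl 4-methoxybenzoate
Conditions: Et3N, DMAP (cat.), CH2Cl2, 0 °C to rt
Reagents that add atoms: none
Why: Nucleophile-catalysed acylation of the secondary C6 hydroxyl; the tertiary C4 hydroxyl does not acylate under these conditions, and C2 is still silylated.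

Step 17
Reactants: 23 (1R,3R,3aS,4S,8aR)-1-(TBSO)-3-hydroxy-6,8a-dimethyl-3-(propan-2-yl)-1,2,3,3a,4,5,8,8a-octahydroazulen-4-yl 4-methoxybenzoate
Product: 24 (1R,3R,3aS,4S,8aR)-1,3-dihydroxy-6,8a-dimethyl-3-(propan-2-yl)-1,2,3,3a,4,5,8,8a-octahydroazulen-4-yl 4-methoxybenzoate
Conditions: HF·pyridine, THF, rt
Reagents that add atoms: none
Why: Fluoride cleavage of the secondary TBS ether under mildly acidic conditions that do not touch the aryl ester or the tertiary alcohol.

Step 18
Reactants: 24 (1R,3R,3aS,4S,8aR)-1,3-dihydroxy-6,8a-dimethyl-3-(propan-2-yl)-1,2,3,3a,4,5,8,8a-octahydroazulen-4-yl 4-methoxybenzoate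
Product: 25 (3R,3aS,4S,8aR)-3-hydroxy-6,8a-dimethyl-1-oxo-3-(propan-2-yl)-1,2,3,3a,4,5,8,8a-octahydroazulen-4-yl 4-methoxybenzoate
Conditions: Dess–Martin periodinane, NaHCO3, CH2Cl2, 0 °C to rt
Reagents that add atoms: none
Why: Dess–Martin oxidation of the only secondary alcohol to the C2 ketone; the tertiary alcohol cannot be oxidised, and the neutral buffered medium spares the β-hydroxy ketone from dehydration.

## Compound list

1 | (S)-terpinen-4-ol, (1S)-4-methyl-1-(propan-2-yl)cyclohex-3-en-1-ol | CC1=CC[C@](O)(C(C)C)CC1 | starting material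
2 | (1R,3R)-4-methyl-1-(propan-2-yl)cyclohex-4-ene-1,3-diol | CC1=CC[C@](O)(C(C)C)C[C@H]1O | intermediate
3 | (1R,3R)-3-(TBSO)-4-methyl-1-(propan-2-yl)cyclohex-4-en-1-ol | CC1=CC[C@](O)(C(C)C)C[C@H]1O[Si](C)(C)C(C)(C)C | intermediate
4 | (4R,6R)-6-(TBSO)-1-methyl-4-(propan-2-yl)-4-(TESO)cyclohex-1-ene | CC1=CC[C@](O[Si](CC)(CC)CC)(C(C)C)C[C@H]1O[Si](C)(C)C(C)(C)C | intermediate
5 | (3S,5R)-5-(TBSO)-6-oxo-3-(propan-2-yl)-3-(TESO)heptanal | CC(=O)[C@H](O[Si](C)(C)C(C)(C)C)C[C@@](O[Si](CC)(CC)CC)(C(C)C)CC=O | intermediate
6 | (3R,5R)-3-(TBSO)-2-methyl-5-(propan-2-yl)-5-(TESO)cyclopent-1-ene-1-carbaldehyde | O=CC1=C(C)[C@H](O[Si](C)(C)C(C)(C)C)C[C@@]1(O[Si](CC)(CC)CC)C(C)C | intermediate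
7 | 1-[(3R,5R)-3-(TBSO)-2-methyl-5-(propan-2-yl)-5-(TESO)cyclopent-1-en-1-yl]ethan-1-ol (both carbinol epimers) | CC(O)C1=C(C)[C@H](O[Si](C)(C)C(C)(C)C)C[C@@]1(O[Si](CC)(CC)CC)C(C)C | intermediate
8 | 1-[(3R,5R)-3-(TBSO)-2-methyl-5-(propan-2-yl)-5-(TESO)cyclopent-1-en-1-yl]ethan-1-one | CC(=O)C1=C(C)[C@H](O[Si](C)(C)C(C)(C)C)C[C@@]1(O[Si](CC)(CC)CC)C(C)C | intermediate
9 | (1R,4R)-1-(TBSO)-2-methyl-4-(propan-2-yl)-4-(TESO)-3-[1-(TESO)ethenyl]cyclopent-2-ene | C=C(O[Si](CC)(CC)CC)C1=C(C)[C@H](O[Si](C)(C)C(C)(C)C)C[C@@]1(O[Si](CC)(CC)CC)C(C)C | intermediate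
10 | methyl acetoacetate (methyl 3-oxobutanoate) | COC(=O)CC(C)=O | starting material
11 | methyl 2-diazo-3-oxobutanoate | COC(=O)C(=[N+]=[N-])C(C)=O | intermediate
12 | methyl 2-diazo-3-hydroxybutanoate (racemic) | COC(=O)C(=[N+]=[N-])C(C)O | intermediate
13 | methyl 2-diazobut-3-enoate | COC(=O)C(=[N+]=[N-])C=C | intermediate
14 | methyl (1S,2R)-2-[(3R,5R)-3-(TBSO)-2-methyl-5-(propan-2-yl)-5-(TESO)cyclopent-1-en-1-yl]-1-ethenyl-2-(TESO)cyclopropane-1-carboxylate | COC(=O)[C@]1(C=C)C[C@@]1(O[Si](CC)(CC)CC)C2=C(C)[C@H](O[Si](C)(C)C(C)(C)C)C[C@@]2(O[Si](CC)(CC)CC)C(C)C | intermediate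
15 | methyl (1R,3R,8aR)-1-(TBSO)-8a-methyl-3-(propan-2-yl)-3,4-bis(TESO)-1,2,3,5,8,8a-hexahydroazulene-6-carboxylate | COC(=O)C1=CC[C@@]2(C)[C@H](O[Si](C)(C)C(C)(C)C)C[C@@](O[Si](CC)(CC)CC)(C(C)C)C2=C(O[Si](CC)(CC)CC)C1 | intermediate
16 | [(1R,3R,8aR)-1-(TBSO)-8a-methyl-3-(propan-2-yl)-3,4-bis(TESO)-1,2,3,5,8,8a-hexahydroazulen-6-yl]methanol | OCC1=CC[C@@]2(C)[C@H](O[Si](C)(C)C(C)(C)C)C[C@@](O[Si](CC)(CC)CC)(C(C)C)C2=C(O[Si](CC)(CC)CC)C1 | intermediate
17 | [(1R,3R,8aR)-1-(TBSO)-8a-methyl-3-(propan-2-yl)-3,4-bis(TESO)-1,2,3,5,8,8a-hexahydroazulen-6-yl]methyl methanesulfonate | CS(=O)(=O)OCC1=CC[C@@]2(C)[C@H](O[Si](C)(C)C(C)(C)C)C[C@@](O[Si](CC)(CC)CC)(C(C)C)C2=C(O[Si](CC)(CC)CC)C1 | intermediate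
18 | (1R,3R,8aR)-1-(TBSO)-6,8a-dimethyl-3-(propan-2-yl)-3,4-bis(TESO)-1,2,3,5,8,8a-hexahydroazulene | CC1=CC[C@@]2(C)[C@H](O[Si](C)(C)C(C)(C)C)C[C@@](O[Si](CC)(CC)CC)(C(C)C)C2=C(O[Si](CC)(CC)CC)C1 | intermediate
19 | (1R,3R,3aR,8aR)-1-(TBSO)-6,8a-dimethyl-3-(propan-2-yl)-3-(TESO)-2,3,3a,5,8,8a-hexahydroazulen-4(1H)-one | CC1=CC[C@@]2(C)[C@H](O[Si](C)(C)C(C)(C)C)C[C@@](O[Si](CC)(CC)CC)(C(C)C)[C@@H]2C(=O)C1 | intermediate
20 | (1R,3R,3aR,8aR)-1-(TBSO)-3-hydroxy-6,8a-dimethyl-3-(propan-2-yl)-2,3,3a,5,8,8a-hexahydroazulen-4(1H)-one | CC1=CC[C@@]2(C)[C@H](O[Si](C)(C)C(C)(C)C)C[C@@](O)(C(C)C)[C@@H]2C(=O)C1 | intermediate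
21 | (1R,3R,3aS,4S,8aR)-1-(TBSO)-6,8a-dimethyl-3-(propan-2-yl)-1,2,3,3a,4,5,8,8a-octahydroazulene-3,4-diol | CC1=CC[C@@]2(C)[C@H](O[Si](C)(C)C(C)(C)C)C[C@@](O)(C(C)C)[C@@H]2[C@@H](O)C1 | intermediate
22 | 4-methoxybenzoyl chloride | COc1ccc(cc1)C(Cl)=O | starting material
23 | (1R,3R,3aS,4S,8aR)-1-(TBSO)-3-hydroxy-6,8a-dimethyl-3-(propan-2-yl)-1,2,3,3a,4,5,8,8a-octahydroazulen-4-yl 4-methoxybenzoate | COc1ccc(C(=O)O[C@H]2CC(C)=CC[C@@]3(C)[C@H](O[Si](C)(C)C(C)(C)C)C[C@@](O)(C(C)C)[C@H]23)cc1 | intermediate
24 | (1R,3R,3aS,4S,8aR)-1,3-dihydroxy-6,8a-dimethyl-3-(propan-2-yl)-1,2,3,3a,4,5,8,8a-octahydroazulen-4-yl 4-methoxybenzoate | COc1ccc(C(=O)O[C@H]2CC(C)=CC[C@@]3(C)[C@H](O)C[C@@](O)(C(C)C)[C@H]23)cc1 | intermediate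
25 | (3R,3aS,4S,8aR)-3-hydroxy-6,8a-dimethyl-1-oxo-3-(propan-2-yl)-1,2,3,3a,4,5,8,8a-octahydroazulen-4-yl 4-methoxybenzoate | COc1ccc(C(=O)O[C@H]2CC(C)=CC[C@@]3(C)C(=O)C[C@@](O)(C(C)C)[C@H]23)cc1 | target

## Step count and least certain steps

Total: 18 steps. Longest linear sequence: 15 steps (steps 1–7 and 11–18, from 1 to 25); the three steps to 13 run in parallel.

**Step 11 (key step).** The cyclopropanation may take the wrong face, or place the silyloxy group instead of the cyclopentenyl group cis to the vinyl group, so that the rearrangement is delayed or diverted. The diazo ester may also be lost by electrocyclisation before carbene transfer, and the donor–acceptor cyclopropane may open in a polar way. The cause is that a 1,1-disubstituted enol ether on a crowded ring offers the catalyst little to choose between, and the Cope step is slow at a fully substituted terminus.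
Fallback, from 6 back to 20, closing ring B by olefin metathesis after an anionic oxy-Cope rearrangement has made C1 quaternary. Allylmagnesium bromide adds to 6 to give 1-[(3R,5R)-3-(TBSO)-2-methyl-5-(propan-2-yl)-5-(TESO)cyclopent-1-en-1-yl]but-3-en-1-ol F1. Its potassium alkoxide (KH, 18-crown-6, THF) rearranges, carrying the allyl group to C1 on the face away from the C2 silyloxy group, and protonation of the aldehyde enolate gives (1R,2R,3R,5R)-3-(TBSO)-2-methyl-2-(prop-2-en-1-yl)-5-(propan-2-yl)-5-(TESO)cyclopentane-1-carbaldehyde F2. 2-Methylallylmagnesium chloride gives the carbinol 1-[(1S,2R,3R,5R)-3-(TBSO)-2-methyl-2-(prop-2-en-1-yl)-5-(propan-2-yl)-5-(TESO)cyclopentyl]-3-methylbut-3-en-1-ol F3. Dess–Martin oxidation gives 1-[(1R,2R,3R,5R)-3-(TBSO)-2-methyl-2-(prop-2-en-1-yl)-5-(propan-2-yl)-5-(TESO)cyclopentyl]-3-methylbut-3-en-1-one F4. HF·pyridine frees the tertiary alcohol to give 1-[(1R,2R,3R,5R)-3-(TBSO)-5-hydroxy-2-methyl-2-(prop-2-en-1-yl)-5-(propan-2-yl)cyclopentyl]-3-methylbut-3-en-1-one F5. Ring-closing metathesis with RuCl2(=CHPh)(PCy3)(H2IMes), the second-generation Grubbs catalyst, forms C8=C9 and gives 20.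

**Step 14.** Ketonisation may take place on the β face of C5 and give the cis ring fusion. The α face is flanked by the isopropyl group and by C10, so the facial preference rests only on the three β substituents. Partial loss of the C2 TBS ether during the slower cleavage of the tertiary TES ether is the second risk.
Fallback, from 18 back to 20, replacing kinetic by thermodynamic control. The cis-fused ketone obtained from 18 under the same conditions, (1R,3R,3aS,8aR)-1-(TBSO)-3-hydroxy-6,8a-dimethyl-3-(propan-2-yl)-2,3,3a,5,8,8a-hexahydroazulen-4(1H)-one F9, is equilibrated at C5 with a weak non-nucleophilic base (DBU, toluene, 40 °C). The trans-fused 20 is expected to be favoured because there C6 stands cis to the C4 hydroxyl, which can hydrogen-bond to the carbonyl, and not cis to the isopropyl group. The base is kept weak because retro-aldol opening of C4–C5 is the limit of this method.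

**Step 1.** The hydroxyl may enter trans to the C4 hydroxyl, the alcohol may be over-oxidised to the enone, and some oxidation of the vinylic methyl group may occur. The axial preference is opposed here by a 1,3-diaxial contact with the C4 hydroxyl.
Fallback, from 1 back to 2, by an oxidation, reduction and inversion relay. The crude allylic alcohols from 1 are oxidised (MnO2, CH2Cl2) to the single enone (5R)-5-hydroxy-2-methyl-5-(propan-2-yl)cyclohex-2-en-1-one F6. Luche reduction (NaBH4, CeCl3·7H2O, MeOH) returns 2 together with its epimer (1R,3S)-4-methyl-1-(propan-2-yl)cyclohex-4-ene-1,3-diol F7. F7 is inverted by Mitsunobu esterification (4-nitrobenzoic acid, PPh3, diisopropyl azodicarboxylate) to (1R,5R)-5-hydroxy-2-methyl-5-(propan-2-yl)cyclohex-2-en-1-yl 4-nitrobenzoate F8, and methanolysis (K2CO3, MeOH) gives 2.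

**Step 15.** Hydride delivery may fail or come from the α face, because exchange of a hindered tertiary hydroxyl onto boron is slow and an undirected reduction then competes.
Fallback, from 20 back to 23, setting C6 by inversion instead of by delivery. Reduction with NaBH4 (MeOH, 0 °C) gives the C6 epimer (1R,3R,3aS,4R,8aR)-1-(TBSO)-6,8a-dimethyl-3-(propan-2-yl)-1,2,3,3a,4,5,8,8a-octahydroazulene-3,4-diol F10, alone or beside 21. Mitsunobu esterification of F10 with 4-methoxybenzoic acid (PPh3, diisopropyl azodicarboxylate) inverts C6 and gives 23 directly.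

## Further compounds

F1 | step 11 | 1-[(3R,5R)-3-(TBSO)-2-methyl-5-(propan-2-yl)-5-(TESO)cyclopent-1-en-1-yl]but-3-en-1-ol | C=CCC(O)C1=C(C)[C@H](O[Si](C)(C)C(C)(C)C)C[C@@]1(O[Si](CC)(CC)CC)C(C)C
F2 | step 11 | (1R,2R,3R,5R)-3-(TBSO)-2-methyl-2-(prop-2-en-1-yl)-5-(propan-2-yl)-5-(TESO)cyclopentane-1-carbaldehyde | O=C[C@@H]1[C@@](C)(CC=C)[C@H](O[Si](C)(C)C(C)(C)C)C[C@@]1(O[Si](CC)(CC)CC)C(C)C
F3 | step 11 | 1-[(1S,2R,3R,5R)-3-(TBSO)-2-methyl-2-(prop-2-en-1-yl)-5-(propan-2-yl)-5-(TESO)cyclopentyl]-3-methylbut-3-en-1-ol | CC(=C)CC(O)[C@@H]1[C@@](C)(CC=C)[C@H](O[Si](C)(C)C(C)(C)C)C[C@@]1(O[Si](CC)(CC)CC)C(C)C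
F4 | step 11 | 1-[(1R,2R,3R,5R)-3-(TBSO)-2-methyl-2-(prop-2-en-1-yl)-5-(propan-2-yl)-5-(TESO)cyclopentyl]-3-methylbut-3-en-1-one | CC(=C)CC(=O)[C@@H]1[C@@](C)(CC=C)[C@H](O[Si](C)(C)C(C)(C)C)C[C@@]1(O[Si](CC)(CC)CC)C(C)C
F5 | step 11 | 1-[(1R,2R,3R,5R)-3-(TBSO)-5-hydroxy-2-methyl-2-(prop-2-en-1-yl)-5-(propan-2-yl)cyclopentyl]-3-methylbut-3-en-1-one | CC(=C)CC(=O)[C@@H]1[C@@](C)(CC=C)[C@H](O[Si](C)(C)C(C)(C)C)C[C@@]1(O)C(C)C
F6 | step 1 | (5R)-5-hydroxy-2-methyl-5-(propan-2-yl)cyclohex-2-en-1-one | CC1=CC[C@](O)(C(C)C)CC1=O
F7 | step 1 | (1R,3S)-4-methyl-1-(propan-2-yl)cyclohex-4-ene-1,3-diol | CC1=CC[C@](O)(C(C)C)C[C@@H]1O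
F8 | step 1 | (1R,5R)-5-hydroxy-2-methyl-5-(propan-2-yl)cyclohex-2-en-1-yl 4-nitrobenzoate | CC1=CC[C@](O)(C(C)C)C[C@H]1OC(=O)c2ccc(cc2)[N+](=O)[O-]
F9 | step 14 | (1R,3R,3aS,8aR)-1-(TBSO)-3-hydroxy-6,8a-dimethyl-3-(propan-2-yl)-2,3,3a,5,8,8a-hexahydroazulen-4(1H)-one | CC1=CC[C@@]2(C)[C@H](O[Si](C)(C)C(C)(C)C)C[C@@](O)(C(C)C)[C@H]2C(=O)C1
F10 | step 15 | (1R,3R,3aS,4R,8aR)-1-(TBSO)-6,8a-dimethyl-3-(propan-2-yl)-1,2,3,3a,4,5,8,8a-octahydroazulene-3,4-diol | CC1=CC[C@@]2(C)[C@H](O[Si](C)(C)C(C)(C)C)C[C@@](O)(C(C)C)[C@@H]2[C@H](O)C1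
A1 | alternative 1 | (2R,3R,4R)-2-(but-2-yn-1-yl)-3-ethenyl-4-hydroxy-2-methyl-4-(propan-2-yl)cyclopentan-1-one | CC#CC[C@@]1(C)C(=O)C[C@@](O)(C(C)C)[C@@H]1C=C
A2 | alternative 2 | (3R,8aR)-4-methoxy-6,8a-dimethyl-3-(propan-2-yl)-3-(TESO)-3,8a-dihydroazulen-1(2H)-one | COC1=C2[C@](O[Si](CC)(CC)CC)(C(C)C)CC(=O)[C@]2(C)C=CC(C)=C1
A3 | alternative 3 | (1R,6S,7S)-6-(TBSO)-7-ethenyl-1,4-dimethylcyclohept-3-ene-1-carboxylic acid | CC1=CC[C@@](C)(C(=O)O)[C@H](C=C)[C@@H](O[Si](C)(C)C(C)(C)C)C1
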